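Which of the four set-ups ends with the most L, and how far does the stirred tank fall behind the closed flask? Here are the flasks, the readings and the questions.

in all of them: J 0.21 mM
- eta: Z 0.10 M; Q 2 equiv; G 0.19 mol%; run made earlier
- gamma: Z 0.10 M; Q 2 equiv; G 0.095 mol%; run made earlier
- delta: Z 0.10 M; Q 2 equiv; G 0.38 mol%; run made earlier
- ash: Z 0.10 M (fed, over 16.0 min); Q 2.00 equiv; G 0.19 mol%; all but Z at the start; Z goes in evenly over 16.0 min, the run ends at 20 min; time 20 min
- elm: Z 0.10 M; Q 2.00 equiv; G 0.19 mol%; a closed flask charged with all of it at once and left for 20 min; time 20 min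
- maple: Z 0.10 M; Q 2.00 equiv (fed, over 16.0 min); G 0.19 mol%; all but Q at the start; Q goes in evenly over 16.0 min, the run ends at 20 min; time 20 min
- oak: Z 0.10 M; Q 2.00 equiv; G 0.19 mol%; one stirred flow tank at steady state, fed with the mixture as stated, mean residence time 20 min

| run | time / min | L / % | Z / % |
|---|---|---|---|
| eta | 1.00 | 15.6 | 84.4 |
| eta | 3.00 | 34.9 | 64.9 |
| eta | 6.00 | 49.1 | 48.6 |
| eta | 8.00 | 55.2 | 43.6 |
| eta | 12.0 | 62.1 | 36.4 |
| gamma | 1.33 | 19.2 | 79.8 |
| gamma | 4.00 | 40.1 | 58.2 |
| gamma | 8.00 | 54.9 | 42.2 |
| gamma | 12.0 | 61.4 | 36.2 |
| gamma | 15.0 | 63.6 | 34.0 |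
| delta | 1.33 | 20.0 | 80.9 |
| delta | 4.00 | 41.6 | 58.4 |
| delta | 8.00 | 55.3 | 42.5 |
| delta | 12.0 | 61.0 | 36.6 |
| delta | 15.0 | 63.1 | 34.2 |

(scatter of a reading: 0.5 percentage points)

- the stated concentrations are those of everything mixed, before any reaction; amounts are the same in each set-up
- the feed brings no volume worth counting
- the earlier runs were made in a closed, stirred flask
- a reading or a percentage of L counts all its forms, free or not

- the set-up with the highest amount of L at the outlet or at the end, in percent of the Z put in ("none" if the first two lie within 2 percentage points) (ash / elm / maple / oak / none)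
- amount of L at the outlet or at the end, in percent of the Z put in, ash
- amount of L at the outlet or at the end, in percent of the Z put in, elm
- amount of L at the outlet or at the end, in percent of the Z put in, maple
- amount of L at the outlet or at the end, in percent of the Z put in, oak

The stirred tank, oak, is the set-up I can reckon straight from a table. At steady state it holds a single mixture, the outlet's, so its L must equal the residence time times the rate at that mixture. I take that rate from the eta run, which has oak's charge, assuming a closed flask at the same L holds about the same mixture. So I guess a level, read the slope there, multiply by 20 min, and put the answer back.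

Between 6.00 min and 8.00 min the eta run stands near 52.2%, and its slope times 20 min gives 61.0%. That is more than the guess, so the level reads higher. The next row pair stands near 58.6% and gives 34.5%, which is less than that guess, so the level reads between them.

A straight line between the two row pairs gives the tank level, the L at which the batch slope times the residence time returns that same L: 53.9%. It is a reading, and slopes from such close rows carry the scatter. The eta run passes this level at 7.57 min, so the tank's 20 min buys less than a closed flask's 20 min.

The forecast names elm best, with elm 65.5%, ash 59.5%, maple 60% and oak 54.5%; for oak it says “the steady-state balance gives” about 55%. My level of 53.9% lies lower than the forecast's oak value.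

The flask gives elm as best, with elm 65.4%, ash 59.3%, maple 58.9% and oak 52.8%.

    L + G ⇌ E + G, rate k1*[G]*[L] forward; the back reaction follows from the equilibrium constant (k = 0.770 /M/s)
    Q + L ⇌ X, settled at all times (K = 71.0 /M)
    G + J ⇌ D (K = 3000 /M, k = 3.30 /M/s)
    Z + Q ⇌ L (K = 4.80 /M, k = 0.0150 /M/s)
    Z + Q ⇌ E (K = 16.0 /M, k = 3.90 × 10⁻⁴ /M/s)

The oak tank holds Z at 0.0444 M. Elm has the eta charge, so on the eta readings it passes my tank level of 53.9% at 7.57 min, and its remaining 12.4 min carry it to 65.4%.

All runs are simulated from invented constants, and the scatter is random.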